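Turn the question round and ask how steeply the reacted part would have to follow c(free base) for Sunday's, Saturday's and Monday's flasks to show a rise.

| flask | electrophile | free base | protonated nucleophile | remark | time |
|---|---|---|---|---|---|
| blue | 0.50 M (fed, over 80 s) | 0.15 M | 0.90 M | run made earlier |  |
| ochre | 1 M (fed, over 80 s) | 0.15 M | 0.60 M | run made earlier |  |
| Sunday's | 0.50 M (fed, over 80 s) | 0.150 M | 0.600 M |  | 6.0 min |
| Saturday's | 0.50 M (fed, over 80 s) | 0.220 M | 0.600 M |  | 6.0 min |
| Monday's | 0.50 M (fed, over 80 s) | 0.340 M | 0.600 M |  | 6.0 min |

| run | time / min | electrophile / % | target / % |
|---|---|---|---|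
| blue | 0.667 | 49.8 | 0.6 |
| blue | 1.33 | 98.9 | 1.3 |
| blue | 2.00 | 97.9 | 1.9 |
| blue | 2.50 | 96.1 | 3.5 |
| blue | 3.00 | 95.9 | 3.4 |
| blue | 4.00 | 95.4 | 5.1 |
| ochre | 0.250 | 18.5 | 0.8 |
| ochre | 0.667 | 49.6 | 0 |
| ochre | 1.33 | 99.6 | 0.7 |
| ochre | 2.00 | 98.2 | 1.6 |
| ochre | 3.00 | 97.4 | 1.9 |
| ochre | 4.00 | 96.9 | 3.2 |

(each reading ± 0.5 percentage points)

- percentages count the whole charge, also what has not yet gone in
- no earlier run changes the charge of free base; that part of a forecast is a guess

- part of the electrophile that has reacted at the end, Sunday's
- part of the electrophile that has reacted at the end, Saturday's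
- part of the electrophile that has reacted at the end, Monday's
- what raising the concentration of free base from its lowest to its highest value here does to the part of the electrophile that has reacted (changes below 5 percentage points count as none) (it rises / no change / it falls)

In the ochre run the target stands at 3.2% at 4.00 min. Counted from the middle of the feed, that is 0.00960 min⁻¹ of the charge, read as a pseudo-first-order loss of electrophile. The blue run's target reading at that time is 1.59 times the ochre run's, against a ratio of 1.50 in c(protonated nucleophile), though the two runs differ in electrophile charge as well. Sunday's flask has the ochre run's c(protonated nucleophile) but 0.50 M of electrophile against 1 M; taking the percentage as independent of that charge, this reckoning puts Sunday's flask at 5.12%.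

Monday's flask has 2.27 times Sunday's c(free base). For a rise, its reacted part must reach Sunday's plus the margin, 10.1%. The logarithm of the ratio of that part to Sunday's over the logarithm of the ratio of charges is the critical order, the apparent reaction order in free base at which the change from Sunday's to Monday's flask just reaches the margin: 0.833. No run has varied free base, so the true order is a guess. The band from zero up to the critical order is wider than the band from there to first order, so this reckoning weakly commits to no change.

The forecast gives 5.3%, 7.5% and 11%, and so "it rises", “Assuming the base is needed to free or deprotonate the nucleophile”. On the trend it differs from this reckoning.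

The flasks give 6.10%, 6.98% and 8.32%, a change of 2.2 percentage points: no change.

    electrophile + nucleophile → acid set free + target (k = 0.0420 M⁻¹ s⁻¹)
    nucleophile + acid set free ⇌ protonated nucleophile, settled at all times (K = 8000 M⁻¹)
    acid set free + free base ⇌ salt of the base (K = 55000 M⁻¹, k = 0.0650 M⁻¹ s⁻¹)
    target ⇌ isomer of the product (K = 0.200, k = 0.110 s⁻¹)

From Sunday's to Monday's the apparent order is 0.378, lower than the critical order 0.833 reckoned from the ochre run. A neighbouring flask, like Sunday's but with 0.090 M of free base, gives 5.29%. From there, a rise by the margin on the step up to Sunday's charge has a critical order of 1.30, while the step shows an apparent order of 0.280.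

The earlier runs and the new flask are simulated from invented constants; scatter was added.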